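**Plan**

- Retrosynthesis: once the 7-O-MOM group is taken off, the two aryl–CH2 bonds C6–C1″ (prenyl, ring A) and C3′–C1‴ (geranyl, ring B) are cut in one operation, each chain going back to a tertiary allyl ether on the oxygen beside it (O5 and O4′).
- Enabling feature: on ring A, C6 is the only CH ortho to O5 (the other ortho atom is the ring-fusion carbon C4a), and on ring B, C3′ is ortho to O4′. Each chain can therefore travel from its own oxygen to its carbon by a [3,3] shift.
- Forward order: no ring is built, since all three arrive with (S)-naringenin. O7 is masked, then the C10 unit is joined to O4′ and the C5 unit to O5 as tertiary propargyl ethers; copper catalysis is chosen because it gives only the tertiary ether, also at the hydrogen-bonded 5-OH. One Lindlar reduction makes both allyl ethers, one heating moves both chains to carbon, and the MOM group leaves last.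
- Stereochemistry: C2 (S) is bought and is not a reacting centre in any step. The E alkene of the geranyl chain is set in the chair transition state of the O4′→C3′ shift. The ether carbon of the C10 unit is carried as both epimers because it ends as an sp2 carbon.

Key step: step 5

Assumption: (2S)-naringenin is taken as purchasable in high enantiomeric purity; because flavanones can racemise through the ring-opened chalcone, every basic step is run at or below room temperature and the optical purity should be checked after steps 1–3.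

**Step 1**
Reactants: 1 (2S)-naringenin
Product: 2 (2S)-7-O-(methoxymethyl)naringenin
Conditions: MOMCl (1.0 equiv), i-Pr2NEt (1.2 equiv), THF, 0 °C
Reagents that add atoms: chloromethyl methyl ether, COCCl
Why: Williamson-type O-alkylation: with one equivalent of MOMCl and a hindered amine at 0 °C the most acidic phenol, the 7-OH para to the C4 carbonyl, should be alkylated ahead of the ordinary 4′-OH and the hydrogen-bonded 5-OH, under conditions too mild to open the pyranone ring at C2.

**Step 2**
Reactants: 2 (2S)-7-O-(methoxymethyl)naringenin; 3 (±)-dehydrolinalool (3,7-dimethyloct-6-en-1-yn-3-ol)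
Product: 5 (2S)-7-O-MOM-4′-O-(3,7-dimethyloct-6-en-1-yn-3-yl)naringenin, via dehydrolinalyl trifluoroacetate 4 (not isolated)
Conditions: 3 (1.3 equiv), (CF3CO)2O, DBU, MeCN, −5 °C; then 2, DBU, CuCl2·2H2O (1 mol %), MeCN, −5 → 0 °C, N2
Reagents that add atoms: none
Why: Copper-catalysed propargylic etherification (copper acetylide/allenylidene pathway) of the phenoxide with the trifluoroacetate made in situ gives only the tertiary propargyl aryl ether, the free 4′-OH should react well ahead of the chelated 5-OH, and the unresolved ether carbon does not matter because it becomes sp2 in step 5.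

**Step 3**
Reactants: 5 (2S)-7-O-MOM-4′-O-(3,7-dimethyloct-6-en-1-yn-3-yl)naringenin; 6 3-chloro-3-methylbut-1-yne
Product: 7 (2S)-7-O-MOM-4′-O-(3,7-dimethyloct-6-en-1-yn-3-yl)-5-O-(2-methylbut-3-yn-2-yl)naringenin
Conditions: 6 (3 equiv), DBU (3 equiv), CuCl2·2H2O (2 mol %), MeCN, 0 °C → rt, N2; pH 7 buffer quench
Reagents that add atoms: none
Why: The same copper-catalysed propargylic etherification is pushed with excess electrophile onto the hydrogen-bonded 5-OH, the only acidic site left, and is kept cold and quenched at neutral pH because the fully etherified flavanone could otherwise open to the chalcone and lose the C2 configuration.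

**Step 4**
Reactants: 7 (2S)-7-O-MOM-4′-O-(3,7-dimethyloct-6-en-1-yn-3-yl)-5-O-(2-methylbut-3-yn-2-yl)naringenin
Product: 8 (2S)-7-O-MOM-4′-O-linalyl-5-O-(2-methylbut-3-en-2-yl)naringenin
Conditions: H2 (1 atm), Lindlar catalyst, quinoline, EtOAc, 0 °C → rt, stopped after 2 equiv H2; product kept cold
Reagents that add atoms: none
Why: Lindlar semihydrogenation should take both terminal alkynes to vinyl groups while leaving the trisubstituted alkene, the ketone and the benzylic C2–O bond alone, which is the standard passage from a tertiary propargyl aryl ether to the tertiary allyl ether needed for a Claisen shift.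

**Step 5**
Reactants: 8 (2S)-7-O-MOM-4′-O-linalyl-5-O-(2-methylbut-3-en-2-yl)naringenin
Product: 12 (2S)-7-O-MOM derivative of the target, via C6 dienone 9 (not isolated), via mono-rearranged phenol 10 (not isolated), via C3′ dienone 11 (not isolated)
Conditions: PhMe (degassed, 0.02 M), 110 °C, sealed tube; AgNO3–SiO2 chromatography
Reagents that add atoms: none
Why: Two independent concerted [3,3] aromatic Claisen shifts through chair transition states move C1″ from O5 to C6 and C1‴ from O4′ to C3′, and each cyclohexadienone then enolises to the phenol; the ortho-acyl ether on ring A is expected to go first. The closest known reaction is the thermal Claisen rearrangement of 1,1-dimethylallyl aryl ethers to ortho-prenylphenols, which runs at about this temperature. No ring is closed and no stereocentre is made: the ether carbon of the linalyl group becomes the sp2 carbon C3‴, so both epimers of 8 converge, and C2 is not involved under neutral aprotic conditions. Regiochemistry is fixed by the substrate, because C6 is the only ortho CH of O5 and the two ortho positions of O4′ are equivalent, while a further Cope shift from C6 to C8 would have to bond the hindered CMe2 terminus to the ring and should lose to enolisation. The (2‴E) geometry needs the homoprenyl chain rather than the methyl group in the pseudo-equatorial site of the chair, a preference expected to be only modest, so the (2‴Z) neryl isomer is the anticipated main by-product and is to be removed on silver nitrate-impregnated silica.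

**Step 6**
Reactants: 12 (2S)-7-O-MOM derivative of the target
Product: 13 target
Conditions: 3 M aq HCl–MeOH (1:5), rt → 40 °C
Reagents that add atoms: none
Why: Acid-catalysed methanolysis of the phenolic MOM acetal, a deprotection well known on prenylated flavanones, should outrun protonation of the trisubstituted alkenes and acid-induced opening at C2 if it is stopped at full conversion, so the side chains and the (2S) centre are expected to survive.

**Compound list**

1 | (2S)-naringenin | O=C1C[C@@H](c2ccc(O)cc2)Oc2cc(O)cc(O)c12 | starting material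
2 | (2S)-5-hydroxy-2-(4-hydroxyphenyl)-7-(methoxymethoxy)chroman-4-one (7-O-MOM-naringenin) | Oc1ccc([C@@H]2CC(=O)c3c(cc(OCOC)cc3O)O2)cc1 | intermediate
3 | (±)-dehydrolinalool, 3,7-dimethyloct-6-en-1-yn-3-ol | CC(C)=CCCC(C)(O)C#C | starting material
4 | dehydrolinalyl trifluoroacetate, 3,7-dimethyloct-6-en-1-yn-3-yl trifluoroacetate (racemic, not isolated) | CC(C)=CCCC(C)(OC(=O)C(F)(F)F)C#C | intermediate
5 | (2S)-5-hydroxy-7-(methoxymethoxy)-2-{4-[(3,7-dimethyloct-6-en-1-yn-3-yl)oxy]phenyl}chroman-4-one, both epimers at the ether carbon | C#CC(C)(CCC=C(C)C)Oc1ccc([C@@H]2CC(=O)c3c(cc(OCOC)cc3O)O2)cc1 | intermediate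
6 | 3-chloro-3-methylbut-1-yne | CC(C)(Cl)C#C | starting material
7 | (2S)-7-(methoxymethoxy)-5-[(2-methylbut-3-yn-2-yl)oxy]-2-{4-[(3,7-dimethyloct-6-en-1-yn-3-yl)oxy]phenyl}chroman-4-one, both epimers at the ether carbon | C#CC(C)(CCC=C(C)C)Oc1ccc([C@@H]2CC(=O)c3c(cc(OCOC)cc3OC(C)(C)C#C)O2)cc1 | intermediate
8 | (2S)-7-(methoxymethoxy)-5-[(2-methylbut-3-en-2-yl)oxy]-2-{4-[(3,7-dimethylocta-1,6-dien-3-yl)oxy]phenyl}chroman-4-one, both epimers at the linalyl carbon | C=CC(C)(CCC=C(C)C)Oc1ccc([C@@H]2CC(=O)c3c(cc(OCOC)cc3OC(C)(C)C=C)O2)cc1 | intermediate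
9 | C6 dienone: keto tautomer formed by the O5→C6 shift, (2S)-7-(methoxymethoxy)-6-(3-methylbut-2-enyl)-2-{4-[(3,7-dimethylocta-1,6-dien-3-yl)oxy]phenyl}-2,3-dihydrochromene-4,5(6H)-dione, C6 unassigned (not isolated) | C=CC(C)(CCC=C(C)C)Oc1ccc([C@@H]2CC(=O)C3=C(C=C(OCOC)C(CC=C(C)C)C3=O)O2)cc1 | intermediate
10 | mono-rearranged phenol: (2S)-5-hydroxy-7-(methoxymethoxy)-6-(3-methylbut-2-enyl)-2-{4-[(3,7-dimethylocta-1,6-dien-3-yl)oxy]phenyl}chroman-4-one (not isolated) | C=CC(C)(CCC=C(C)C)Oc1ccc([C@@H]2CC(=O)c3c(cc(OCOC)c(CC=C(C)C)c3O)O2)cc1 | intermediate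
11 | C3′ dienone: keto tautomer of 12 formed by the O4′→C3′ shift, ring B as a 6-[(2E)-geranyl]cyclohexa-2,4-dien-1-one, C3′ unassigned (not isolated) | CC(C)=CCC/C(C)=C/CC1C=C([C@@H]2CC(=O)c3c(cc(OCOC)c(CC=C(C)C)c3O)O2)C=CC1=O | intermediate
12 | (2S)-5-hydroxy-2-{3-[(2E)-3,7-dimethylocta-2,6-dienyl]-4-hydroxyphenyl}-7-(methoxymethoxy)-6-(3-methylbut-2-enyl)chroman-4-one | CC(C)=CCC/C(C)=C/Cc1cc([C@@H]2CC(=O)c3c(cc(OCOC)c(CC=C(C)C)c3O)O2)ccc1O | intermediate
13 | (2S)-5,7-dihydroxy-2-{3-[(2E)-3,7-dimethylocta-2,6-dienyl]-4-hydroxyphenyl}-6-(3-methylbut-2-enyl)chroman-4-one | CC(C)=CCC/C(C)=C/Cc1cc([C@@H]2CC(=O)c3c(cc(O)c(CC=C(C)C)c3O)O2)ccc1O | target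

**Step count**

Total steps: 6. Longest linear sequence: 6 (1 → 13).

**Steps most likely to fail**

Step 5. What may go wrong: weak geometric control in the O4′→C3′ shift, because methyl and homoprenyl compete almost evenly for the pseudo-equatorial site. A large share of the neryl isomer is then formed, and some of the linalyl group may be lost by retro-ene elimination. Fallback: the geranyl chain is brought in with its E alkene already made and is moved to carbon by a [1,3] shift instead of a [3,3] shift. Setting out from 2, a Mitsunobu etherification of the 4′-OH with geraniol (PPh3, DIAD, THF, 0 °C) should give the 4′-O-geranyl ether F1. Copper-catalysed propargylation of its 5-OH with 6 under the conditions of step 3 gives the 5-O-(2-methylbut-3-yn-2-yl) ether F2, and Lindlar reduction gives the 5-O-(2-methylbut-3-en-2-yl) ether F3. Heating in toluene at 110 °C moves only the tertiary group from O5 to C6, the primary geranyl ether being inert at this temperature, and gives the 6-prenyl 4′-O-geranyl compound F4. Montmorillonite K10 in CH2Cl2 at 0 °C then promotes the known clay-mediated [1,3] O→C shift of the geranyl group to C3′ with the alkene geometry of geraniol retained, and the route is rejoined at 12.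

Step 3. What may go wrong: slow O-alkylation of the hydrogen-bonded 5-phenoxide, and base-induced opening and reclosure of the pyranone ring during long exposure to DBU, which would erode the C2 configuration. Fallback: the carbonyl is taken away for the duration of the alkylation. From 5, NaBH4 in MeOH at 0 °C gives the flavan-4-ol F5 (C4 epimers), in which the 5-OH is an ordinary phenol and C2 can no longer open by a retro-oxa-Michael path. Propargylation with 6 (CuCl2·2H2O, DBU, MeCN, 0 °C) gives the 5-O-(2-methylbut-3-yn-2-yl) flavan-4-ol F6. Buffered Dess–Martin oxidation (NaHCO3, CH2Cl2, 0 °C) restores the ketone and returns to the route at 7.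

Step 6. What may go wrong: acid-induced cyclisation of the prenyl and geranyl chains onto the neighbouring phenols (chroman formation) or addition of methanol to the alkenes during MOM cleavage. Fallback: the MOM group is removed before any phenol sits next to an alkene. From 7, HCl in MeOH at rt removes the acetal while the tertiary propargyl ethers, whose ethynyl groups disfavour ionisation, should hold, giving the 7-hydroxy bis-propargyl ether F7. Lindlar reduction gives the 7-hydroxy bis-allyl ether F8. The double Claisen rearrangement of step 5, run on this free phenol, then delivers 13 directly.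

**Further compounds**

F1 | step 5 | (2S)-4′-O-[(2E)-geranyl]-7-O-MOM-naringenin | CC(C)=CCC/C(C)=C/COc1ccc([C@@H]2CC(=O)c3c(cc(OCOC)cc3O)O2)cc1
F2 | step 5 | (2S)-4′-O-[(2E)-geranyl]-7-O-MOM-5-O-(2-methylbut-3-yn-2-yl)naringenin | CC(C)=CCC/C(C)=C/COc1ccc([C@@H]2CC(=O)c3c(cc(OCOC)cc3OC(C)(C)C#C)O2)cc1
F3 | step 5 | (2S)-4′-O-[(2E)-geranyl]-7-O-MOM-5-O-(2-methylbut-3-en-2-yl)naringenin | CC(C)=CCC/C(C)=C/COc1ccc([C@@H]2CC(=O)c3c(cc(OCOC)cc3OC(C)(C)C=C)O2)cc1
F4 | step 5 | (2S)-4′-O-[(2E)-geranyl]-7-O-MOM-6-prenylnaringenin | CC(C)=CCC/C(C)=C/COc1ccc([C@@H]2CC(=O)c3c(cc(OCOC)c(CC=C(C)C)c3O)O2)cc1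
F5 | step 3 | (2S)-7-(methoxymethoxy)-2-{4-[(3,7-dimethyloct-6-en-1-yn-3-yl)oxy]phenyl}chroman-4,5-diol, C4 epimers | C#CC(C)(CCC=C(C)C)Oc1ccc([C@@H]2CC(O)c3c(cc(OCOC)cc3O)O2)cc1
F6 | step 3 | (2S)-7-(methoxymethoxy)-5-[(2-methylbut-3-yn-2-yl)oxy]-2-{4-[(3,7-dimethyloct-6-en-1-yn-3-yl)oxy]phenyl}chroman-4-ol, C4 epimers | C#CC(C)(CCC=C(C)C)Oc1ccc([C@@H]2CC(O)c3c(cc(OCOC)cc3OC(C)(C)C#C)O2)cc1
F7 | step 6 | (2S)-7-hydroxy-5-[(2-methylbut-3-yn-2-yl)oxy]-2-{4-[(3,7-dimethyloct-6-en-1-yn-3-yl)oxy]phenyl}chroman-4-one | C#CC(C)(CCC=C(C)C)Oc1ccc([C@@H]2CC(=O)c3c(cc(O)cc3OC(C)(C)C#C)O2)cc1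
F8 | step 6 | (2S)-7-hydroxy-5-[(2-methylbut-3-en-2-yl)oxy]-2-{4-[(3,7-dimethylocta-1,6-dien-3-yl)oxy]phenyl}chroman-4-one | C=CC(C)(CCC=C(C)C)Oc1ccc([C@@H]2CC(=O)c3c(cc(O)cc3OC(C)(C)C=C)O2)cc1
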